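**Retrosynthetic overview**

1. Structural feature: ring A is fused through C4a–C8a to a pyran whose remaining atoms O1–C2–C3–C4 can act as a four-atom tether between two alkynes, and the ring A oxygens sit on alternate carbons (C5, C7, C8a), where three oxygen-substituted alkynes would deliver them.
2. Key disconnection: C4a–C8a, C5–C6 and C7–C8 by a rhodium-catalysed [2+2+2] cycloaddition of a diyne (C2 ethynyl ether, C4 siloxyalkyne) with ethoxyacetylene; the pyran ring and ring A form in this one step, and the pendant aryl ring is carried in from 2,4,6-trimethoxybenzaldehyde.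
3. The C2/C3/C4 triad is set beforehand: syn (Z)-γ-isopropylallylboration (C2, C3), a γ-lactone, and trans methallylation (C4). The lactone carbon becomes C4a through lactol/alkyne homologation (an open γ-hydroxy ester would simply relactonise), C5–O comes from acetylide oxygenation, and the fragile ethynyl ether is made last.
4. End game: desilylation, fourfold Rieche formylation (C6, C8, C3', C5') and BCl3 dealkylation.

Key step: step 11

Assumption: the (Z)-allylborane made from (+)-Ipc2BOMe is taken to attack the Re face of aldehyde 1, as it does with other aryl aldehydes; racemic BINAP suffices in step 11 because no stereocentre is formed there.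

**Route**

Step 1
Reactants: 1 2,4,6-trimethoxybenzaldehyde; 2 (Z)-4-methylpent-2-ene
Product: 5 (1R,2S)-2-(propan-2-yl)-1-(2,4,6-trimethoxyphenyl)but-3-en-1-ol, via (Z)-(4-methylpent-2-en-1-yl)potassium 3 (not isolated), via (Z)-(4-methylpent-2-en-1-yl)diisopinocampheylborane 4 (not isolated)
Conditions: n-BuLi, KOt-Bu, THF, −78 to −45 °C; (+)-Ipc2BOMe, −78 °C; BF3·OEt2; 1, −78 °C; NaOH, H2O2
Reagents that add atoms: none
Why: Brown asymmetric allylboration, in which n-BuLi/KOt-Bu metalation of 2 keeps the Z geometry, the (Z)-γ-isopropylallylborane 4 reacts through a closed chair transition state to give the syn adduct, and the isopinocampheyl groups direct attack to the Re face of 1, setting the future C2 as R and C3 as S.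

Step 2
Reactants: 5 (1R,2S)-2-(propan-2-yl)-1-(2,4,6-trimethoxyphenyl)but-3-en-1-ol
Product: 7 (1R,2R)-2-(propan-2-yl)-1-(2,4,6-trimethoxyphenyl)butane-1,4-diol, via B-alkyl-9-borabicyclo[3.3.1]nonane 6 (not isolated)
Conditions: 9-BBN, THF, 0 °C to rt; NaOH, H2O2, 0 °C
Reagents that add atoms: hydrogen peroxide, OO
Why: anti-Markovnikov hydroboration–oxidation of the terminal vinyl group with a bulky borane, which touches no stereocentre (the descriptor at the isopropyl-bearing carbon changes only through priorities).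

Step 3
Reactants: 7 (1R,2R)-2-(propan-2-yl)-1-(2,4,6-trimethoxyphenyl)butane-1,4-diol
Product: 8 (4R,5R)-4-(propan-2-yl)-5-(2,4,6-trimethoxyphenyl)oxolan-2-one (cis lactone)
Conditions: 2,2,6,6-tetramethylpiperidine-1-oxyl (TEMPO, cat.), PhI(OAc)2, NaHCO3, CH2Cl2, rt
Reagents that add atoms: none
Why: oxoammonium-mediated oxidative lactonisation of a 1,4-diol, in which the primary alcohol is oxidised selectively, the lactol forms and is oxidised on, and bicarbonate keeps the acid-labile benzylic C–O bond from ionising.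

Step 4
Reactants: 8 (4R,5R)-4-(propan-2-yl)-5-(2,4,6-trimethoxyphenyl)oxolan-2-one; 9 3-bromo-2-methylprop-1-ene (methallyl bromide)
Product: 11 (3S,4S,5R)-3-(2-methylprop-2-en-1-yl)-4-(propan-2-yl)-5-(2,4,6-trimethoxyphenyl)oxolan-2-one, via lactone lithium enolate 10 (not isolated)
Conditions: LiN(i-Pr)2, THF, −78 °C; 9, −78 to −40 °C
Reagents that add atoms: none
Why: lactone enolate alkylation, in which the electrophile approaches the planar enolate anti to the neighbouring isopropyl group (and the aryl group on the same face), setting the future C4 trans to C3.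

Step 5
Reactants: 11 (3S,4S,5R)-3-(2-methylprop-2-en-1-yl)-4-(propan-2-yl)-5-(2,4,6-trimethoxyphenyl)oxolan-2-one
Product: 12 (3S,4S,5R)-3-(2-methylpropyl)-4-(propan-2-yl)-5-(2,4,6-trimethoxyphenyl)oxolan-2-one
Conditions: H2 (1 atm), RhCl(PPh3)3 (cat.), benzene–EtOH, rt
Reagents that add atoms: none
Why: homogeneous hydrogenation of the 1,1-disubstituted alkene with RhCl(PPh3)3, chosen over Pd/C so that the electron-rich benzylic lactone C–O bond is not hydrogenolysed.

Step 6
Reactants: 12 (3S,4S,5R)-3-(2-methylpropyl)-4-(propan-2-yl)-5-(2,4,6-trimethoxyphenyl)oxolan-2-one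
Product: 13 (3S,4S,5R)-3-(2-methylpropyl)-4-(propan-2-yl)-5-(2,4,6-trimethoxyphenyl)oxolan-2-ol (lactol, anomer mixture)
Conditions: i-Bu2AlH, CH2Cl2, −78 °C; MeOH, aq. KNaC4H4O6
Reagents that add atoms: none
Why: partial hydride reduction of a γ-lactone, whose tetrahedral aluminium alkoxide is stable at −78 °C and gives the lactol on work-up.

Step 7
Reactants: 13 (3S,4S,5R)-3-(2-methylpropyl)-4-(propan-2-yl)-5-(2,4,6-trimethoxyphenyl)oxolan-2-ol
Product: 15 (1R,2S,3S)-3-(2-methylpropyl)-2-(propan-2-yl)-1-(2,4,6-trimethoxyphenyl)pent-4-yn-1-ol, via open-chain hydroxy aldehyde 14 (not isolated)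
Conditions: dimethyl (1-diazo-2-oxopropyl)phosphonate, K2CO3, MeOH, 0 °C to rt
Reagents that add atoms: dimethyl (1-diazo-2-oxopropyl)phosphonate, CC(=O)C(=[N+]=[N-])P(=O)(OC)OC
Why: Ohira–Bestmann (Seyferth–Gilbert) homologation of the lactol through its open hydroxy aldehyde form, which turns the lactone carbon into the future C4a, frees the C2 hydroxyl, and under mild carbonate conditions should leave the α-stereocentre (future C4) intact.

Step 8
Reactants: 15 (1R,2S,3S)-3-(2-methylpropyl)-2-(propan-2-yl)-1-(2,4,6-trimethoxyphenyl)pent-4-yn-1-ol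
Product: 18 (1R,2S,3S)-3-(2-methylpropyl)-2-(propan-2-yl)-5-[tri(propan-2-yl)silyloxy]-1-(2,4,6-trimethoxyphenyl)pent-4-yn-1-ol, via dilithium alkoxide acetylide 16 (not isolated), via dilithium alkoxide ynolate 17 (not isolated)
Conditions: n-BuLi (2 equiv), THF, −78 °C; t-BuOOLi (from t-BuOOH, LiN(SiMe3)2), −78 to 0 °C; i-Pr3SiCl, −78 to 0 °C
Reagents that add atoms: tert-butyl hydroperoxide, CC(C)(C)OO; triisopropylsilyl chloride, CC(C)[Si](Cl)(C(C)C)C(C)C
Why: oxygenation of a lithium acetylide by lithium tert-butyl peroxide to the ynolate followed by O-silylation with a bulky chlorosilane, in which the hindered secondary lithium alkoxide, like the lithium tert-butoxide formed alongside, should not be silylated at low temperature.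

Step 9
Reactants: 18 (1R,2S,3S)-3-(2-methylpropyl)-2-(propan-2-yl)-5-[tri(propan-2-yl)silyloxy]-1-(2,4,6-trimethoxyphenyl)pent-4-yn-1-ol; 19 trichloroethylene
Product: 21 (1R,2S,3S)-1-[(E)-1,2-dichloroethenyloxy]-3-(2-methylpropyl)-2-(propan-2-yl)-5-[tri(propan-2-yl)silyloxy]-1-(2,4,6-trimethoxyphenyl)pent-4-yne, via potassium alkoxide 20 (not isolated)
Conditions: KH, THF, 0 °C to rt; 19, rt
Reagents that add atoms: none
Why: addition of an alkoxide to dichloroacetylene generated in the flask from trichloroethylene (the trichloroethylene route to ynol ethers), which works on hindered secondary benzylic alcohols, gives the (E)-dichlorovinyl ether by anti addition, and leaves C2 untouched because only the O–H bond reacts.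

Step 10
Reactants: 21 (1R,2S,3S)-1-[(E)-1,2-dichloroethenyloxy]-3-(2-methylpropyl)-2-(propan-2-yl)-5-[tri(propan-2-yl)silyloxy]-1-(2,4,6-trimethoxyphenyl)pent-4-yne
Product: 24 (1R,2S,3S)-1-(ethynyloxy)-3-(2-methylpropyl)-2-(propan-2-yl)-5-[tri(propan-2-yl)silyloxy]-1-(2,4,6-trimethoxyphenyl)pent-4-yne, via chloroethynyl ether 22 (not isolated), via lithium alkoxyacetylide 23 (not isolated)
Conditions: n-BuLi (2.2 equiv), THF, −78 to −40 °C; H2O, −78 °C; kept below 0 °C and used at once
Reagents that add atoms: none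
Why: base-induced dehydrochlorination and chlorine–lithium exchange of a 1,2-dichlorovinyl ether followed by cold protonation of the lithium alkoxyacetylide, with the bulky O–Si(i-Pr)3 group expected to resist n-BuLi at −78 °C and the product kept cold because loss of ketene and benzylic ionisation are its likely decay paths.

Step 11
Reactants: 24 (1R,2S,3S)-1-(ethynyloxy)-3-(2-methylpropyl)-2-(propan-2-yl)-5-[tri(propan-2-yl)silyloxy]-1-(2,4,6-trimethoxyphenyl)pent-4-yne; 25 ethoxyacetylene
Product: 26 (2R,3S,4S)-7-ethoxy-4-(2-methylpropyl)-3-(propan-2-yl)-5-[tri(propan-2-yl)silyloxy]-2-(2,4,6-trimethoxyphenyl)chromane (2,3-cis, 3,4-trans)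
Conditions: [Rh(cod)2]BF4 (10 mol %), rac-2,2'-bis(diphenylphosphino)-1,1'-binaphthyl (BINAP, 10 mol %), H2 then Ar, CH2Cl2; 25 (5 equiv); slow addition of 24, 0 °C to rt
Reagents that add atoms: none
Why: Proposed new method: the cationic monovalent rhodium–BINAP fragment, freed of cyclooctadiene by hydrogen, should bind both alkynes of 24 and couple them oxidatively to a trivalent rhodacyclopentadiene (C4a–C8a bond), after which ethoxyacetylene inserts into a Rh–C bond and reductive elimination forms C5–C6 and C7–C8 and releases the benzene ring. The closest known reaction type is the cationic rhodium–bisphosphine [2+2+2] cycloaddition of tethered 1,7-diynes with a monoalkyne, alkynyl ethers included; what is untested is a diyne built from an O-linked ethynyl ether and a siloxyalkyne. The pyran ring closes in the oxidative coupling, where the O1–C2–C3–C4 tether makes the C4a–C8a bond intramolecular and six-membered, and ring A closes by the formal [4+2] union of the rhodacycle with the third alkyne. No stereocentre is formed, and C2, C3 and C4 are spectator sp3 carbons of the tether. The step needs insertion with the ethoxy-bearing carbon next to C8 and the CH carbon next to C5, which the bulk of the OSi(i-Pr)3 group at the C5 terminus against the bare C8–H terminus should enforce, and it needs cross-cyclisation to win over homotrimerisation, which slow addition of 24 to excess 25 should secure. Working between 0 °C and room temperature should keep the secondary ethynyl ether ahead of its thermal loss of ketene.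

Step 12
Reactants: 26 (2R,3S,4S)-7-ethoxy-4-(2-methylpropyl)-3-(propan-2-yl)-5-[tri(propan-2-yl)silyloxy]-2-(2,4,6-trimethoxyphenyl)chromane
Product: 27 (2R,3S,4S)-7-ethoxy-4-(2-methylpropyl)-3-(propan-2-yl)-2-(2,4,6-trimethoxyphenyl)chroman-5-ol
Conditions: n-Bu4NF, THF, 0 °C
Reagents that add atoms: none
Why: fluoride cleavage of an aryl silyl ether, driven by the Si–F bond and the good phenoxide leaving group, with nothing else in 26 reactive toward fluoride.

Step 13
Reactants: 27 (2R,3S,4S)-7-ethoxy-4-(2-methylpropyl)-3-(propan-2-yl)-2-(2,4,6-trimethoxyphenyl)chroman-5-ol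
Product: 28 (2R,3S,4S)-2-(3,5-diformyl-2,4,6-trimethoxyphenyl)-7-ethoxy-5-hydroxy-4-(2-methylpropyl)-3-(propan-2-yl)chromane-6,8-dicarbaldehyde
Conditions: Cl2CHOMe (excess), TiCl4, CH2Cl2, −78 to 0 °C; ice–water
Reagents that add atoms: dichloromethyl methyl ether, COC(Cl)Cl; water, O
Why: Rieche formylation, in which each ring is a 2-alkyl-1,3,5-trioxygenated benzene whose two free positions are each flanked by two oxygen substituents and so should take two formyl groups with excess reagent, the titanium phenoxide at C5 directing the first entry to C6.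

Step 14
Reactants: 28 (2R,3S,4S)-2-(3,5-diformyl-2,4,6-trimethoxyphenyl)-7-ethoxy-5-hydroxy-4-(2-methylpropyl)-3-(propan-2-yl)chromane-6,8-dicarbaldehyde
Product: 29 sideroxylonal B, (2R,3S,4S)-2-(3,5-diformyl-2,4,6-trihydroxyphenyl)-5,7-dihydroxy-4-(2-methylpropyl)-3-(propan-2-yl)chromane-6,8-dicarbaldehyde
Conditions: BCl3 (excess), CH2Cl2, −78 °C to rt; H2O
Reagents that add atoms: none
Why: chelation-assisted Lewis acid dealkylation of aryl ethers, in which every methoxy group and the ethoxy group lies ortho to a formyl group that anchors boron and delivers chloride to the alkyl carbon, while the secondary O1–C2 bond, whose cation is destabilised by the diformylated ring, should be spared.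

**Compound list**

1 | 2,4,6-trimethoxybenzaldehyde | COc1cc(OC)c(C=O)c(OC)c1 | starting material
2 | (Z)-4-methylpent-2-ene | C/C=C\C(C)C | starting material
3 | (Z)-(4-methylpent-2-en-1-yl)potassium | [K]C/C=C\C(C)C | intermediate (not isolated)
4 | (Z)-(4-methylpent-2-en-1-yl)diisopinocampheylborane, isopinocampheyl groups from (−)-α-pinene | CC(C)/C=C\CB([C@H]1C[C@H]2C[C@@H]([C@@H]1C)C2(C)C)[C@H]1C[C@H]2C[C@@H]([C@@H]1C)C2(C)C | intermediate (not isolated)
5 | (1R,2S)-2-(propan-2-yl)-1-(2,4,6-trimethoxyphenyl)but-3-en-1-ol (syn) | C=C[C@H](C(C)C)[C@@H](O)c1c(OC)cc(OC)cc1OC | intermediate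
6 | 9-[(3R,4R)-4-hydroxy-3-(propan-2-yl)-4-(2,4,6-trimethoxyphenyl)butyl]-9-borabicyclo[3.3.1]nonane | C(CB1C2CCCC1CCC2)[C@H](C(C)C)[C@@H](O)c1c(OC)cc(OC)cc1OC | intermediate (not isolated)
7 | (1R,2R)-2-(propan-2-yl)-1-(2,4,6-trimethoxyphenyl)butane-1,4-diol | OCC[C@H](C(C)C)[C@@H](O)c1c(OC)cc(OC)cc1OC | intermediate
8 | (4R,5R)-4-(propan-2-yl)-5-(2,4,6-trimethoxyphenyl)oxolan-2-one (cis) | O=C1C[C@H](C(C)C)[C@H](c2c(OC)cc(OC)cc2OC)O1 | intermediate
9 | 3-bromo-2-methylprop-1-ene (methallyl bromide) | C=C(C)CBr | starting material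
10 | lithium enolate of lactone 8 | [Li]OC1=C[C@H](C(C)C)[C@H](c2c(OC)cc(OC)cc2OC)O1 | intermediate (not isolated)
11 | (3S,4S,5R)-3-(2-methylprop-2-en-1-yl)-4-(propan-2-yl)-5-(2,4,6-trimethoxyphenyl)oxolan-2-one (3,4-trans, 4,5-cis) | O=C1[C@@H](CC(C)=C)[C@H](C(C)C)[C@H](c2c(OC)cc(OC)cc2OC)O1 | intermediate
12 | (3S,4S,5R)-3-(2-methylpropyl)-4-(propan-2-yl)-5-(2,4,6-trimethoxyphenyl)oxolan-2-one | O=C1[C@@H](CC(C)C)[C@H](C(C)C)[C@H](c2c(OC)cc(OC)cc2OC)O1 | intermediate
13 | (3S,4S,5R)-3-(2-methylpropyl)-4-(propan-2-yl)-5-(2,4,6-trimethoxyphenyl)oxolan-2-ol (anomer mixture) | OC1[C@@H](CC(C)C)[C@H](C(C)C)[C@H](c2c(OC)cc(OC)cc2OC)O1 | intermediate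
14 | (2S,3S)-3-[(R)-hydroxy(2,4,6-trimethoxyphenyl)methyl]-4-methyl-2-(2-methylpropyl)pentanal | CC(C)C[C@H](C=O)[C@H](C(C)C)[C@@H](O)c1c(OC)cc(OC)cc1OC | intermediate (not isolated)
15 | (1R,2S,3S)-3-(2-methylpropyl)-2-(propan-2-yl)-1-(2,4,6-trimethoxyphenyl)pent-4-yn-1-ol | CC(C)C[C@H](C#C)[C@H](C(C)C)[C@@H](O)c1c(OC)cc(OC)cc1OC | intermediate
16 | dilithium alkoxide acetylide of 15 | CC(C)C[C@H](C#C[Li])[C@H](C(C)C)[C@@H](O[Li])c1c(OC)cc(OC)cc1OC | intermediate (not isolated)
17 | dilithium alkoxide ynolate derived from 15 | CC(C)C[C@H](C#CO[Li])[C@H](C(C)C)[C@@H](O[Li])c1c(OC)cc(OC)cc1OC | intermediate (not isolated)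
18 | (1R,2S,3S)-3-(2-methylpropyl)-2-(propan-2-yl)-5-[tri(propan-2-yl)silyloxy]-1-(2,4,6-trimethoxyphenyl)pent-4-yn-1-ol | CC(C)C[C@H](C#CO[Si](C(C)C)(C(C)C)C(C)C)[C@H](C(C)C)[C@@H](O)c1c(OC)cc(OC)cc1OC | intermediate
19 | trichloroethylene | ClC=C(Cl)Cl | starting material
20 | potassium alkoxide of 18 | CC(C)C[C@H](C#CO[Si](C(C)C)(C(C)C)C(C)C)[C@H](C(C)C)[C@@H](O[K])c1c(OC)cc(OC)cc1OC | intermediate (not isolated)
21 | (1R,2S,3S)-1-[(E)-1,2-dichloroethenyloxy]-3-(2-methylpropyl)-2-(propan-2-yl)-5-[tri(propan-2-yl)silyloxy]-1-(2,4,6-trimethoxyphenyl)pent-4-yne | CC(C)C[C@H](C#CO[Si](C(C)C)(C(C)C)C(C)C)[C@H](C(C)C)[C@@H](O/C(Cl)=C\Cl)c1c(OC)cc(OC)cc1OC | intermediate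
22 | (1R,2S,3S)-1-(chloroethynyloxy) analogue of 24 | CC(C)C[C@H](C#CO[Si](C(C)C)(C(C)C)C(C)C)[C@H](C(C)C)[C@@H](OC#CCl)c1c(OC)cc(OC)cc1OC | intermediate (not isolated)
23 | lithium acetylide of 24 (lithium alkoxyacetylide) | CC(C)C[C@H](C#CO[Si](C(C)C)(C(C)C)C(C)C)[C@H](C(C)C)[C@@H](OC#C[Li])c1c(OC)cc(OC)cc1OC | intermediate (not isolated)
24 | (1R,2S,3S)-1-(ethynyloxy)-3-(2-methylpropyl)-2-(propan-2-yl)-5-[tri(propan-2-yl)silyloxy]-1-(2,4,6-trimethoxyphenyl)pent-4-yne (key precursor) | CC(C)C[C@H](C#CO[Si](C(C)C)(C(C)C)C(C)C)[C@H](C(C)C)[C@@H](OC#C)c1c(OC)cc(OC)cc1OC | intermediate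
25 | ethoxyacetylene | CCOC#C | starting material
26 | (2R,3S,4S)-7-ethoxy-4-(2-methylpropyl)-3-(propan-2-yl)-5-[tri(propan-2-yl)silyloxy]-2-(2,4,6-trimethoxyphenyl)chromane | CC(C)C[C@@H]1c2c(O[Si](C(C)C)(C(C)C)C(C)C)cc(OCC)cc2O[C@@H](c2c(OC)cc(OC)cc2OC)[C@H]1C(C)C | intermediate
27 | (2R,3S,4S)-7-ethoxy-4-(2-methylpropyl)-3-(propan-2-yl)-2-(2,4,6-trimethoxyphenyl)chroman-5-ol | CC(C)C[C@@H]1c2c(O)cc(OCC)cc2O[C@@H](c2c(OC)cc(OC)cc2OC)[C@H]1C(C)C | intermediate
28 | (2R,3S,4S)-2-(3,5-diformyl-2,4,6-trimethoxyphenyl)-7-ethoxy-5-hydroxy-4-(2-methylpropyl)-3-(propan-2-yl)chromane-6,8-dicarbaldehyde | CC(C)C[C@@H]1c2c(O)c(C=O)c(OCC)c(C=O)c2O[C@@H](c2c(OC)c(C=O)c(OC)c(C=O)c2OC)[C@H]1C(C)C | intermediate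
29 | sideroxylonal B | CC(C)C[C@@H]1c2c(O)c(C=O)c(O)c(C=O)c2O[C@@H](c2c(O)c(C=O)c(O)c(C=O)c2O)[C@H]1C(C)C | target

**Step count**

Total steps: 14. Longest linear sequence: 14 steps (from 1 or 2 to 29).

**Steps most likely to fail**

1. Step 11 (labelled step). The ethynyl ether may decay by loss of ketene or benzylic ionisation before it cyclises, ethoxyacetylene may trimerise with itself, the third alkyne may insert with the wrong orientation, or the bulky siloxyalkyne may not enter the metallacycle.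

2. Step 9. The potassium alkoxide may take the silyl group from the ynol oxygen, or the hindered alkoxide may add too slowly to dichloroacetylene. The fallback avoids the alkoxide, sets out from 18 and comes back at 24. Formylation (acetic formic anhydride, pyridine, 0 °C) gives the formate F1. Ramirez dibromo-olefination of the formate carbonyl (PPh3, CBr4, CH2Cl2, 0 °C) gives the 2,2-dibromovinyl ether F2. Corey–Fuchs-type treatment with n-BuLi (2.2 equiv, THF, −78 °C) and cold water then gives 24 directly, bypassing 21.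

3. Step 13. Formylation may stop short of four groups once each ring is deactivated, and TiCl4 may reversibly open the O1–C2 bond and erode the C2 configuration. The fallback replaces electrophilic formylation by halogenation and metalation, sets out from 26 and comes back at 28. N-Bromosuccinimide (4 equiv, CH2Cl2, 0 °C) gives the 6,8,3',5'-tetrabromide F3. Fourfold bromine–lithium exchange (t-BuLi, THF, −78 °C) and quenching with DMF gives the silylated tetraaldehyde F4. n-Bu4NF in THF then gives 28.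

**Further compounds**

F1 | step 9 | formate ester of 18 | CC(C)C[C@H](C#CO[Si](C(C)C)(C(C)C)C(C)C)[C@H](C(C)C)[C@@H](OC=O)c1c(OC)cc(OC)cc1OC
F2 | step 9 | 2,2-dibromovinyl ether of 18 | CC(C)C[C@H](C#CO[Si](C(C)C)(C(C)C)C(C)C)[C@H](C(C)C)[C@@H](OC=C(Br)Br)c1c(OC)cc(OC)cc1OC
F3 | step 13 | 6,8-dibromo-2-(3,5-dibromo-2,4,6-trimethoxyphenyl) derivative of 26 | CC(C)C[C@@H]1c2c(O[Si](C(C)C)(C(C)C)C(C)C)c(Br)c(OCC)c(Br)c2O[C@@H](c2c(OC)c(Br)c(OC)c(Br)c2OC)[C@H]1C(C)C
F4 | step 13 | 5-O-triisopropylsilyl ether of 28 | CC(C)C[C@@H]1c2c(O[Si](C(C)C)(C(C)C)C(C)C)c(C=O)c(OCC)c(C=O)c2O[C@@H](c2c(OC)c(C=O)c(OC)c(C=O)c2OC)[C@H]1C(C)C
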